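## Structural features

The target is a 2,3-dihydro-1-benzofuran: benzene ring A is fused along C3a–C7a to the five-membered oxygen ring B (O1, C2, C3). C2 carries a 3-oxoprop-1-en-2-yl group (an α-substituted acrolein), C3 an isovaleryloxy group, and C5, para to O1, a 1-(isovaleryloxy)ethyl chain. C2 and C3 are adjacent stereocentres with their substituents cis (2R,3R); the third stereocentre, (R) at the side-chain carbinol, lies across the arene, so neither set can control the other. The C3 ester is benzylic, ortho to the ring oxygen and anti to H2, so acid or base can expel it with aromatization to a benzofuran; the side-chain ester is a para-alkoxybenzylic ester that can ionize and racemize; the enal is a Michael acceptor next to an allylic, oxygen-bearing C2–H. The real difficulty is the cis C2/C3 pair in one absolute sense, made and carried without ever ionizing C3, with the enal appearing last. The key step uses the fact that C3 is a benzylic carbinol carbon and C2 bears both O1 and a 2-propenyl unit: the fragment O–C3–C2–C(CH3)=CH2 is the homoallylic alkoxide of a [2,3]-Wittig shift. Because C3 is tied to O1 through C3a–C7a of ring A, the benzyl allyl ether behind it is necessarily an eight-membered 1,5-benzodioxocine, whose contraction closes ring B.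

## Logic of the disconnections

20 ⇒ 18. The C=O bond of the enal is removed and the formyl carbon goes back to a methyl group. The enal is the most reactive group of 20, and the isopropenyl group of 18 is exactly what the key step leaves, so nothing is carried in masked form. The forward oxidation must take the allylic methyl in preference to H2 and spare two ionizable benzylic esters.

18 ⇒ 16 + 17. Both acyl C–O bonds are cut together because the two esters are identical. This gives a diol and a bought acid chloride and keeps base-labile groups out of all earlier steps. The forward acylation must esterify the hindered C3 hydroxyl without eliminating it.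

16 ⇒ 15. The C–H bond at the side-chain carbinol is cut, which erases the remote stereocentre. An aryl methyl ketone is the most dependable substrate class for reagent-controlled reduction, and no ring stereocentre is near enough to interfere. The forward step needs a catalyst that reduces only the carbonyl beside a 1,1-disubstituted olefin and a free secondary alcohol.

15 ⇒ 14. The carbonyl is returned to a cyclic ketal (two C–O bonds). A mask is needed because the key step uses an alkyllithium; a ketal is preferred over a protected carbinol because it has no benzylic hydrogen for the base to remove. The forward hydrolysis must be gentle enough for the C3 carbinol; the para oxygen makes this ketal unusually easy to open.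

14 ⇒ 12. The C2–C3 bond is cut and the C3 oxygen is reconnected to the methylene carbon of the isopropenyl group, the double bond moving to C2. This one retro-[2,3] operation removes ring B, the C–C bond and both ring stereocentres and leaves an achiral eight-membered ring whose Z olefin is enforced by the ring. The forward step must distinguish two enantiotopic benzylic hydrogens, lithiate there only, reach across the ring, and follow the concerted [2,3] path and not the [1,2] one.

12 ⇒ 10. The benzylic C–O bond of the eight-membered ring is cut, with 11 as the species that cyclizes. The cut is on the benzylic side deliberately: a leaving group on the allylic carbon would be vinylogous to the aryloxy group, and the alkoxide would attack the enol-ether carbon (SN2′) to give a six-membered acetal. The forward step is a medium-ring closure that needs dilution, but four of the eight ring atoms are already held cis by the arene and the olefin.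

10 ⇒ 8. The C–Cl bond is traced back to the benzylic hydroxyl. This is clean only because 8 has a single free hydroxyl. The forward step must stay basic for the sake of the enol ether and the ketal.

8 ⇒ 3 + 7. The bond between the aryl oxygen and the vinyl carbon is cut. This is the convergent point, with the olefin geometry already fixed in 7. The forward coupling must go with retention and take the phenol, not the benzylic hydroxyl, of 3; the silyl group of 7 keeps the allylic oxygen out of the coupling and marks it as the later nucleophile.

7 ⇒ 6 ⇒ 4. The O–Si bond, then the C–I and C–CH3 bonds across the former triple bond, are cut. An alkoxide-directed anti-carbometalation of 4 forms both bonds with the Z relationship in one flask. The demand is regio- and stereocontrol of the addition.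

3 ⇒ 2 ⇒ 1. The benzylic alcohol is traced to the ester and the ketal to the ketone of 1, which already has the oxygen, the one-carbon unit and the acetyl group in the 1,2,4-pattern of ring A. Ketalization must come before the hydride reduction.

## Other disconnections considered

Alternative 1: The cut goes through ring A (C3a–C7a and C4–C5). Ring A is traced to the 6-acetylpyridazin-3-yl ether A1, whose side chain already holds C2, C3 and a terminal alkyne. Heating A1 should make the alkyne add across the pyridazine (intramolecular Diels–Alder with inverse electron demand); the N=N unit is then expelled and rings A and B appear together in A2.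
- In its favour: the substitution pattern of ring A is fixed by construction. Both ring stereocentres are made earlier on an open chain and are only carried through a pericyclic step that does not touch them. The reaction class is established for alkyne-tethered pyridazines, so on predictability of the key step this alternative is the better one.
- Against it here: the propargylic 4-methoxybenzyl ether and the tertiary alcohol must survive the cycloaddition temperature. A2 carries C2 as a 2-hydroxypropan-2-yl group, so a regioselective dehydration, an oxidative ether cleavage and the side-chain reduction must all follow. A1 needs its own asymmetric synthesis.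
- Comparison: structurally it builds two rings where the chosen plan builds one on a bought arene. Mechanistically it is a thermal cycloaddition with no stereochemical decision, against a carbanion rearrangement that must make one. In step economy the chosen plan should be clearly shorter.

Alternative 2: The cut removes C3a–C3 and O1–C2 and divides the molecule into the phenol A3 and the epoxy aldehyde A5. The aryloxytitanium triisopropoxide A4 made from A3 should add through its ortho carbon to the aldehyde of A5; the phenoxide oxygen then opens the epoxide at the carbon next to the new carbinol with inversion, closing ring B in the same flask to give A6.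
- In its favour: it is the most convergent plan, the pieces are small, the side-chain stereocentre is present from the start, and two bonds, ring B and both ring stereocentres arise in one operation. On convergence it is better than the chosen plan, and in steps up to the ring at least its equal.
- Against it here: the cis ring needs the adduct with the carbinol oxygen anti to the epoxide oxygen, while a chelating titanium centre may favour the syn adduct. The phenoxide oxygen can also attack the tertiary epoxide carbon, closing a six-membered ring. A5 is a small, sensitive aldehyde. A6 again carries a tertiary alcohol to be dehydrated selectively beside a free benzylic hydroxyl.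
- Comparison: both plans form only ring B, but the chosen plan delivers the isopropenyl group directly. The alternative rests on acyclic 1,2-induction and a 5-exo against 6-endo choice; the chosen plan rests on a ring-fused transition state that allows only cis. Step counts should be close once dehydration and protecting-group steps are included.

Alternative 3: The cut is the C7a–O1 bond. The precursor is the syn-diol A8 on a 4-fluoroacetophenone, to be made by asymmetric dihydroxylation (K2OsO2(OH)4 with a cinchona alkaloid ligand) of the diene A7. Cs2CO3 in DMSO should generate the C2 alkoxide, which displaces fluoride para to the acetyl group (SNAr, 5-exo) to give A9, the same compound as 15.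
- In its favour: the closure is an established reaction type that touches no stereocentre, the syn-diol maps directly onto the cis ring, and the acetyl group is the activating group, so no ketal is needed. The product joins the chosen route three steps before the end. On precedent it is better than the chosen plan, and on step count it should be equal or better.
- Against it here: the dihydroxylation must choose the styrene-type double bond of A7 over the 1,1-disubstituted one, on an electron-poor arene. The closure exposes an enolizable methyl ketone and, once ring B exists, a C3 hydroxyl anti to H2 to carbonate in DMSO, where aldol chemistry and aromatizing elimination are conceivable.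
- Comparison: its key step forms one C–O bond and no stereocentre; the chosen plan forms one C–C bond and two stereocentres. It is a polar addition–elimination against a sigmatropic shift. The chosen plan is preferred here only because it creates the cis pair and the isopropenyl group in one event from a ring without stereocentres, at the price of an untested step.

Key step: step 8

Remark on the structures: the Z descriptor of 12, the (2R,3R) descriptors of 14 and the (R) descriptor of the side chain were re-derived and are mutually consistent (cis ring; same spatial arrangement at C2 in 14 and 20), so no structure was changed. Two chemical corrections were made: an alkyllithium–ligand pair is used for the benzylic lithiation, because LiNR2 bases are too weak for a benzyl alkyl ether, and the leaving group for the eight-membered closure is placed on the benzylic carbon.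

Assumption: the ligand is written as its (S,S) antipode; the sense of induction cannot be derived in advance for this ring system, so the mirror-image ligand is to be used, with nothing else changed, if the first assay shows the (2S,3S) series.

## Route

Step 1
Reactants: 1 methyl 5-acetyl-2-hydroxybenzoate
Product: 2 methyl 2-hydroxy-5-(2-methyl-1,3-dioxolan-2-yl)benzoate
Conditions: HOCH2CH2OH (5 equiv), p-TsOH·H2O (cat.), toluene, reflux, Dean–Stark; Et3N quench
Reagents that add atoms: ethane-1,2-diol (ethylene glycol), OCCO
Why: Acid-catalysed ketalization driven by azeotropic removal of water; the ketone is masked first because every later hydride, base or organolithium would attack it, and any transesterified hydroxyethyl ester converges with 2 in the next reduction.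

Step 2
Reactants: 2 methyl 2-hydroxy-5-(2-methyl-1,3-dioxolan-2-yl)benzoate
Product: 3 2-(hydroxymethyl)-4-(2-methyl-1,3-dioxolan-2-yl)phenol
Conditions: LiAlH4, THF, 0 °C → rt; aq. potassium sodium tartrate work-up
Reagents that add atoms: none
Why: Hydride reduction of the salicylate ester (as its aluminium phenoxide) to the benzylic alcohol; the ketal is inert to hydride and the neutral tartrate work-up avoids acid, to which this electron-rich aryl ketal is sensitive.

Step 3
Reactants: 4 prop-2-yn-1-ol
Product: 6 (2Z)-3-iodo-2-methylprop-2-en-1-ol, via cyclic alkenylmagnesium alkoxide 5 (not isolated)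
Conditions: MeMgBr (3 equiv), CuI (10 mol%), THF, −10 °C → rt; then I2, −20 °C
Reagents that add atoms: methylmagnesium bromide, C[Mg]Br (methyl group; magnesium of 5); iodine, II
Why: Alkoxide-directed, copper-catalysed anti-carbomagnesiation puts the methyl group on the internal carbon and magnesium on the terminal carbon cis to the CH2O group (chelate 5); iodinolysis with retention gives the Z iodide, so the olefin geometry needed for the ring is fixed here.

Step 4
Reactants: 6 (2Z)-3-iodo-2-methylprop-2-en-1-ol
Product: 7 tert-butyl{[(2Z)-3-iodo-2-methylprop-2-en-1-yl]oxy}dimethylsilane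
Conditions: TBSCl, imidazole, CH2Cl2, 0 °C → rt
Reagents that add atoms: tert-butyldimethylsilyl chloride, CC(C)(C)[Si](C)(C)Cl
Why: Standard silylation of a primary alcohol; the silyl ether keeps the allylic oxygen out of the copper coupling and marks it as the later nucleophile, so that the leaving group can be placed on the benzylic carbon alone.

Step 5
Reactants: 3 2-(hydroxymethyl)-4-(2-methyl-1,3-dioxolan-2-yl)phenol; 7 tert-butyl{[(2Z)-3-iodo-2-methylprop-2-en-1-yl]oxy}dimethylsilane
Product: 8 [2-({(1Z)-3-[(tert-butyldimethylsilyl)oxy]-2-methylprop-1-en-1-yl}oxy)-5-(2-methyl-1,3-dioxolan-2-yl)phenyl]methanol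
Conditions: CuI (10 mol%), N,N-dimethylglycine·HCl (30 mol%), Cs2CO3, 1,4-dioxane, 80 °C
Reagents that add atoms: none
Why: Ullmann-type copper-catalysed C–O coupling of a phenoxide with a vinyl iodide, which proceeds with retention of olefin geometry; under carbonate only the phenol is ionized, so the benzylic hydroxyl should stay free, and the iodide has no hydrogen placed for elimination.

Step 6
Reactants: 8 [2-({(1Z)-3-[(tert-butyldimethylsilyl)oxy]-2-methylprop-1-en-1-yl}oxy)-5-(2-methyl-1,3-dioxolan-2-yl)phenyl]methanol
Product: 10 tert-butyl({(2Z)-3-[2-(chloromethyl)-4-(2-methyl-1,3-dioxolan-2-yl)phenoxy]-2-methylprop-2-en-1-yl}oxy)dimethylsilane, via benzylic methanesulfonate 9 (not isolated)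
Conditions: MsCl, Et3N, CH2Cl2, −10 °C; then LiCl, DMF, rt
Reagents that add atoms: lithium chloride, [Li+].[Cl-] (chlorine of 10); methanesulfonyl chloride, CS(=O)(=O)Cl (mesyl group of 9; its chloride can also enter 10)
Why: Sulfonylation of the only free hydroxyl followed by SN2 exchange with chloride gives a benzylic chloride that can be handled; the medium stays basic and non-ionizing, which the enol ether, the ketal and the silyl ether tolerate.

Step 7
Reactants: 10 tert-butyl({(2Z)-3-[2-(chloromethyl)-4-(2-methyl-1,3-dioxolan-2-yl)phenoxy]-2-methylprop-2-en-1-yl}oxy)dimethylsilane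
Product: 12 (2Z)-3-methyl-8-(2-methyl-1,3-dioxolan-2-yl)-4H,6H-1,5-benzodioxocine, via hydroxy chloride 11 (not isolated)
Conditions: TBAF, THF, 0 °C; then slow addition to NaH, THF, 40 °C (final 0.005 M)
Reagents that add atoms: none
Why: Fluoride desilylation frees the allylic alcohol, and its sodium alkoxide closes the eight-membered ring by intramolecular Williamson etherification (8-exo-tet) at the benzylic chloride; the ortho-disubstituted arene and the Z olefin hold four of the eight ring atoms in place, no SN2′ route to a six-membered acetal exists with the leaving group on the benzylic carbon, and high dilution suppresses oligomers.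

Step 8
Reactants: 12 (2Z)-3-methyl-8-(2-methyl-1,3-dioxolan-2-yl)-4H,6H-1,5-benzodioxocine
Product: 14 (2R,3R)-5-(2-methyl-1,3-dioxolan-2-yl)-2-(prop-1-en-2-yl)-2,3-dihydro-1-benzofuran-3-ol, via benzylic organolithium 13 (not isolated)
Conditions: t-BuLi (2 equiv), 2,2-bis[(4S)-4-isopropyl-4,5-dihydro-1,3-oxazol-2-yl]propane (2.2 equiv), hexane/toluene, −78 °C; MeOH quench at −78 °C, aq. NaHCO3
Reagents that add atoms: tert-butyllithium, [Li]C(C)(C)C (lithium of 13 only; no atom other than hydrogen remains in 14)
Why: Proposed new method: the t-BuLi–bis(oxazoline) complex should remove one of the two enantiotopic hydrogens at C6, the most acidic sp3 C–H of 12 because it is flanked by the arene and O5, to give 13 with its carbanion lobe directed across the ring at the enol-ether carbon C2. A concerted [2,3]-sigmatropic (Wittig) shift through the five-membered array C6–O5–C4–C3=C2 then forms the C6–C2 bond, breaks O5–C4 and moves the double bond out to the isopropenyl group; the closest known reaction types are the [2,3]-Wittig ring contraction of macrocyclic allyl ethers and the ligand-controlled enantioselective [2,3]-Wittig rearrangement of acyclic benzyl allyl ethers. Ring B closes by a transannular 5-exo-trig attack of the benzylic carbon on C2, and the eight-membered ring is lost in the same event. The configuration at C3 of 14 is controlled by the chiral ligand, either in the deprotonation or by equilibration of the ligated, configurationally labile organolithium before a shift that takes place with inversion at the lithium-bearing carbon. The configuration at C2 is controlled by the substrate: the arene ties C6 to O1, so the transition state is a bicyclo[3.3.0] array that can only be cis-fused, which places the alkoxide and the isopropenyl group on the same face, and the ring-locked Z olefin leaves no second diastereomeric pathway. The step needs lithiation at C6 and not at the vinylic C2–H, the allylic C4–H2 or the arene position ortho to O1, which the higher acidity of the benzylic ether C–H, the hydrocarbon solvent and −78 °C should secure. It also needs the concerted [2,3] path to outrun the radical [1,2] shift, which low temperature favours, and the dioxolane offers no acidic hydrogen and no electrophilic site to the base.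

Step 9
Reactants: 14 (2R,3R)-5-(2-methyl-1,3-dioxolan-2-yl)-2-(prop-1-en-2-yl)-2,3-dihydro-1-benzofuran-3-ol
Product: 15 1-[(2R,3R)-3-hydroxy-2-(prop-1-en-2-yl)-2,3-dihydro-1-benzofuran-5-yl]ethanone
Conditions: PPTS (10 mol%), acetone/H2O (10:1), rt
Reagents that add atoms: water, O
Why: Acid-catalysed ketal hydrolysis; the dioxolane of an aryl ketone para to an ether oxygen ionizes far more readily than the secondary C3 carbinol, so this weak acid should unmask the ketone without dehydration to the benzofuran or epimerization.

Step 10
Reactants: 15 1-[(2R,3R)-3-hydroxy-2-(prop-1-en-2-yl)-2,3-dihydro-1-benzofuran-5-yl]ethanone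
Product: 16 (2R,3R)-5-[(1R)-1-hydroxyethyl]-2-(prop-1-en-2-yl)-2,3-dihydro-1-benzofuran-3-ol
Conditions: RuCl[(R,R)-TsDPEN](p-cymene) (2 mol%), HCO2Na (5 equiv), H2O/MeOH (1:1), 40 °C
Reagents that add atoms: none
Why: Noyori asymmetric transfer hydrogenation of an aryl methyl ketone; the (R,R)-catalyst is expected to give the (R)-carbinol under pure catalyst control, the ring stereocentres being too remote to interfere, and the bifunctional hydride transfer leaves the isopropenyl group and the free C3 hydroxyl untouched near neutral pH.

Step 11
Reactants: 16 (2R,3R)-5-[(1R)-1-hydroxyethyl]-2-(prop-1-en-2-yl)-2,3-dihydro-1-benzofuran-3-ol; 17 3-methylbutanoyl chloride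
Product: 18 (1R)-1-[(2R,3R)-3-[(3-methylbutanoyl)oxy]-2-(prop-1-en-2-yl)-2,3-dihydro-1-benzofuran-5-yl]ethyl 3-methylbutanoate
Conditions: 17 (3 equiv), pyridine, DMAP (cat.), CH2Cl2, 0 °C → rt
Reagents that add atoms: none
Why: DMAP-catalysed acylation of both secondary alcohols in one operation; only O–H bonds react, so no stereocentre is touched, and the cold, buffered medium avoids ionization of the two benzylic C–O bonds.

Step 12
Reactants: 18 (1R)-1-[(2R,3R)-3-[(3-methylbutanoyl)oxy]-2-(prop-1-en-2-yl)-2,3-dihydro-1-benzofuran-5-yl]ethyl 3-methylbutanoate
Product: 20 (1R)-1-[(2R,3R)-3-[(3-methylbutanoyl)oxy]-2-(3-oxoprop-1-en-2-yl)-2,3-dihydro-1-benzofuran-5-yl]ethyl 3-methylbutanoate (target), via primary allylic alcohol 19 (not isolated)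
Conditions: SeO2 (2 equiv), 1,4-dioxane, 75 °C; aq. NaHCO3 work-up
Reagents that add atoms: selenium dioxide, O=[Se]=O
Why: Riley allylic oxidation: ene reaction at the terminal olefin carbon with hydrogen transfer from the methyl group, [2,3]-shift of the allylseleninic acid to the primary allylic alcohol 19, and further oxidation of 19 by the excess reagent to the enal; for a 1,1-disubstituted olefin the methyl group is expected to react in preference to the methine at C2, and no stereocentre is involved.

## Compound list

1 | methyl 5-acetyl-2-hydroxybenzoate | COC(=O)c1cc(C(C)=O)ccc1O | starting material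
2 | methyl 2-hydroxy-5-(2-methyl-1,3-dioxolan-2-yl)benzoate | COC(=O)c1cc(C2(C)OCCO2)ccc1O | intermediate
3 | 2-(hydroxymethyl)-4-(2-methyl-1,3-dioxolan-2-yl)phenol | OCc1cc(C2(C)OCCO2)ccc1O | intermediate
4 | prop-2-yn-1-ol | C#CCO | starting material
5 | 4-methyl-2,5-dihydro-1,2-oxamagnesole (cyclic (Z)-alkenylmagnesium alkoxide) | CC1=C[Mg]OC1 | intermediate (not isolated)
6 | (2Z)-3-iodo-2-methylprop-2-en-1-ol | OC/C(C)=C\I | intermediate
7 | tert-butyl{[(2Z)-3-iodo-2-methylprop-2-en-1-yl]oxy}dimethylsilane | CC(C)(C)[Si](C)(C)OC/C(C)=C\I | intermediate
8 | [2-({(1Z)-3-[(tert-butyldimethylsilyl)oxy]-2-methylprop-1-en-1-yl}oxy)-5-(2-methyl-1,3-dioxolan-2-yl)phenyl]methanol | CC(C)(C)[Si](C)(C)OC/C(C)=C\Oc1ccc(C2(C)OCCO2)cc1CO | intermediate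
9 | 2-({(1Z)-3-[(tert-butyldimethylsilyl)oxy]-2-methylprop-1-en-1-yl}oxy)-5-(2-methyl-1,3-dioxolan-2-yl)benzyl methanesulfonate | CC(C)(C)[Si](C)(C)OC/C(C)=C\Oc1ccc(C2(C)OCCO2)cc1COS(C)(=O)=O | intermediate (not isolated)
10 | tert-butyl({(2Z)-3-[2-(chloromethyl)-4-(2-methyl-1,3-dioxolan-2-yl)phenoxy]-2-methylprop-2-en-1-yl}oxy)dimethylsilane | CC(C)(C)[Si](C)(C)OC/C(C)=C\Oc1ccc(C2(C)OCCO2)cc1CCl | intermediate
11 | (2Z)-3-[2-(chloromethyl)-4-(2-methyl-1,3-dioxolan-2-yl)phenoxy]-2-methylprop-2-en-1-ol | OC/C(C)=C\Oc1ccc(C2(C)OCCO2)cc1CCl | intermediate (not isolated)
12 | (2Z)-3-methyl-8-(2-methyl-1,3-dioxolan-2-yl)-4H,6H-1,5-benzodioxocine | C/C1=C/Oc2ccc(C3(C)OCCO3)cc2COC1 | intermediate (precursor of the key step)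
13 | (2Z,6R)-6-lithio-3-methyl-8-(2-methyl-1,3-dioxolan-2-yl)-4H,6H-1,5-benzodioxocine, as its bis(oxazoline) complex (C6 labile; drawn as the epimer that leads to 14 by inversion) | C/C1=C/Oc2ccc(C3(C)OCCO3)cc2[C@@H]([Li])OC1 | intermediate (not isolated)
14 | (2R,3R)-5-(2-methyl-1,3-dioxolan-2-yl)-2-(prop-1-en-2-yl)-2,3-dihydro-1-benzofuran-3-ol | C=C(C)[C@H]1Oc2ccc(C3(C)OCCO3)cc2[C@H]1O | intermediate (product of the key step)
15 | 1-[(2R,3R)-3-hydroxy-2-(prop-1-en-2-yl)-2,3-dihydro-1-benzofuran-5-yl]ethanone | C=C(C)[C@H]1Oc2ccc(C(C)=O)cc2[C@H]1O | intermediate
16 | (2R,3R)-5-[(1R)-1-hydroxyethyl]-2-(prop-1-en-2-yl)-2,3-dihydro-1-benzofuran-3-ol | C=C(C)[C@H]1Oc2ccc([C@@H](C)O)cc2[C@H]1O | intermediate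
17 | 3-methylbutanoyl chloride | CC(C)CC(=O)Cl | starting material
18 | (1R)-1-[(2R,3R)-3-[(3-methylbutanoyl)oxy]-2-(prop-1-en-2-yl)-2,3-dihydro-1-benzofuran-5-yl]ethyl 3-methylbutanoate | C=C(C)[C@H]1Oc2ccc([C@@H](C)OC(=O)CC(C)C)cc2[C@H]1OC(=O)CC(C)C | intermediate
19 | (1R)-1-[(2R,3R)-2-(3-hydroxyprop-1-en-2-yl)-3-[(3-methylbutanoyl)oxy]-2,3-dihydro-1-benzofuran-5-yl]ethyl 3-methylbutanoate | C=C(CO)[C@H]1Oc2ccc([C@@H](C)OC(=O)CC(C)C)cc2[C@H]1OC(=O)CC(C)C | intermediate (not isolated)
20 | (1R)-1-[(2R,3R)-3-[(3-methylbutanoyl)oxy]-2-(3-oxoprop-1-en-2-yl)-2,3-dihydro-1-benzofuran-5-yl]ethyl 3-methylbutanoate | C=C(C=O)[C@H]1Oc2ccc([C@@H](C)OC(=O)CC(C)C)cc2[C@H]1OC(=O)CC(C)C | target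

## Step count and least certain steps

Total step count: 12. Longest linear sequence: 10 steps (1 → 2 → 3 → 8 → 10 → 12 → 14 → 15 → 16 → 18 → 20, steps 1, 2 and 5–12; the branch from 4 through steps 3, 4 and 5–12 has the same length).

Step 8 (key step, the only step beyond known chemistry). Three things are most likely to go wrong:
- Lithiation at another site, the vinylic C2–H of the enol ether or the arene position ortho to O1, since t-BuLi is also a reagent for those.
- A ring conformation in which the carbanion lobe does not point at C2, so that the radical [1,2] shift to a seven-membered ring or simple reprotonation takes over.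
- Weak discrimination of the enantiotopic hydrogens because the ligated benzylic organolithium is configurationally labile.

The fallback uses known reaction types only, sets out from 3 and returns at 14. The benzylic alcohol of 3 is oxidized with MnO2 to 2-hydroxy-5-(2-methyl-1,3-dioxolan-2-yl)benzaldehyde F1. The phenol is alkylated with chloroacetone (K2CO3, DMF, rt) to 5-(2-methyl-1,3-dioxolan-2-yl)-2-(2-oxopropoxy)benzaldehyde F2. A proline-catalysed intramolecular aldol addition (5-enolexo, the proline antipode chosen for the 3R series) should give the cis aldol 1-[(2S,3R)-3-hydroxy-5-(2-methyl-1,3-dioxolan-2-yl)-2,3-dihydro-1-benzofuran-2-yl]ethanone F3. This is silylated at once (TESCl, imidazole) to 1-[(2S,3R)-5-(2-methyl-1,3-dioxolan-2-yl)-3-[(triethylsilyl)oxy]-2,3-dihydro-1-benzofuran-2-yl]ethanone F4. Petasis methylenation with Cp2TiMe2 gives triethyl{[(2R,3R)-5-(2-methyl-1,3-dioxolan-2-yl)-2-(prop-1-en-2-yl)-2,3-dihydro-1-benzofuran-3-yl]oxy}silane F5, and TBAF returns 14. This makes the same C2–C3 bond from an enamine instead of a carbanion; its own weak point is dehydration of the aldol to an aromatic benzofuran, hence the immediate silylation and the non-basic methylenation.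

Step 7. The eight-membered closure may lose to intermolecular etherification. Fluoride may substitute the benzylic chloride before the alkoxide does. If the chloride ionizes, the nucleophilic enol-ether carbon can alkylate it in a six-membered closure. The fallback closes the ring at the other bond, sets out from 3 and 6 and returns at 12. Compound 6 is converted with CBr4/PPh3 to (1Z)-3-bromo-1-iodo-2-methylprop-1-ene F6. The dianion of 3 (NaH, 2.2 equiv, THF/DMF) is alkylated at its more nucleophilic alkoxide oxygen to give 2-({[(2Z)-3-iodo-2-methylprop-2-en-1-yl]oxy}methyl)-4-(2-methyl-1,3-dioxolan-2-yl)phenol F7. An intramolecular copper-catalysed O-vinylation (CuI, N,N-dimethylglycine, Cs2CO3, dioxane, high dilution) then gives 12, with no benzylic electrophile ever present beside the enol ether.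

Step 5. Oxidative addition to the hindered, trisubstituted vinyl iodide may be slow; the salicyl alcohol may bind copper as a chelate; prolonged heating could vinylate the benzylic hydroxyl or erode the Z geometry. The fallback reverses the polarity of the olefin partner, sets out from 7 (with 3) and returns at 8. Iodine–lithium exchange on 7 (t-BuLi, −78 °C) and trapping with 2-isopropoxy-4,4,5,5-tetramethyl-1,3,2-dioxaborolane gives, with retention, tert-butyl(dimethyl){[(2Z)-2-methyl-3-(4,4,5,5-tetramethyl-1,3,2-dioxaborolan-2-yl)prop-2-en-1-yl]oxy}silane F8. This is joined to the phenol of 3 by a Chan–Lam oxidative coupling at room temperature (Cu(OAc)2, Et3N, 4 Å sieves, air) to give 8.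

Step 12. Selenous acid at 75 °C may ionize the C3 ester (aromatization) or the side-chain ester; the ene reaction may take H2 instead of a methyl hydrogen; the oxidation may stall at 19. The fallback avoids selenium and heat, sets out from 18 and returns at 20. Ene-type chlorination with hypochlorous acid (Ca(OCl)2, solid CO2, CH2Cl2/H2O, 0 °C) should give (1R)-1-[(2R,3R)-2-(3-chloroprop-1-en-2-yl)-3-[(3-methylbutanoyl)oxy]-2,3-dihydro-1-benzofuran-5-yl]ethyl 3-methylbutanoate F9. Oxidation of the allylic chloride with N-methylmorpholine N-oxide (Ganem-type, MeCN, rt) then gives 20.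

Further compounds
F1 | step 8 | 2-hydroxy-5-(2-methyl-1,3-dioxolan-2-yl)benzaldehyde | O=Cc1cc(C2(C)OCCO2)ccc1O
F2 | step 8 | 5-(2-methyl-1,3-dioxolan-2-yl)-2-(2-oxopropoxy)benzaldehyde | CC(=O)COc1ccc(C2(C)OCCO2)cc1C=O
F3 | step 8 | 1-[(2S,3R)-3-hydroxy-5-(2-methyl-1,3-dioxolan-2-yl)-2,3-dihydro-1-benzofuran-2-yl]ethanone | CC(=O)[C@H]1Oc2ccc(C3(C)OCCO3)cc2[C@H]1O
F4 | step 8 | 1-[(2S,3R)-5-(2-methyl-1,3-dioxolan-2-yl)-3-[(triethylsilyl)oxy]-2,3-dihydro-1-benzofuran-2-yl]ethanone | CC(=O)[C@H]1Oc2ccc(C3(C)OCCO3)cc2[C@H]1O[Si](CC)(CC)CC
F5 | step 8 | triethyl{[(2R,3R)-5-(2-methyl-1,3-dioxolan-2-yl)-2-(prop-1-en-2-yl)-2,3-dihydro-1-benzofuran-3-yl]oxy}silane | C=C(C)[C@H]1Oc2ccc(C3(C)OCCO3)cc2[C@H]1O[Si](CC)(CC)CC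
F6 | step 7 | (1Z)-3-bromo-1-iodo-2-methylprop-1-ene | BrC/C(C)=C\I
F7 | step 7 | 2-({[(2Z)-3-iodo-2-methylprop-2-en-1-yl]oxy}methyl)-4-(2-methyl-1,3-dioxolan-2-yl)phenol | Oc1ccc(C2(C)OCCO2)cc1COC/C(C)=C\I
F8 | step 5 | tert-butyl(dimethyl){[(2Z)-2-methyl-3-(4,4,5,5-tetramethyl-1,3,2-dioxaborolan-2-yl)prop-2-en-1-yl]oxy}silane | CC(C)(C)[Si](C)(C)OC/C(C)=C\B1OC(C)(C)C(C)(C)O1
F9 | step 12 | (1R)-1-[(2R,3R)-2-(3-chloroprop-1-en-2-yl)-3-[(3-methylbutanoyl)oxy]-2,3-dihydro-1-benzofuran-5-yl]ethyl 3-methylbutanoate | C=C(CCl)[C@H]1Oc2ccc([C@@H](C)OC(=O)CC(C)C)cc2[C@H]1OC(=O)CC(C)C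
A1 | alternative 1 | 1-[6-({(3S,4R)-2-hydroxy-4-[(4-methoxybenzyl)oxy]-2-methylhex-5-yn-3-yl}oxy)pyridazin-3-yl]ethanone | CC(C)(O)[C@@H](Oc1ccc(C(C)=O)nn1)[C@H](OCc1ccc(OC)cc1)C#C
A2 | alternative 1 | 1-[(2S,3R)-2-(2-hydroxypropan-2-yl)-3-[(4-methoxybenzyl)oxy]-2,3-dihydro-1-benzofuran-5-yl]ethanone | CC(C)(O)[C@H]1Oc2ccc(C(C)=O)cc2[C@H]1OCc1ccc(OC)cc1
A3 | alternative 2 | 4-[(1R)-1-(tert-butyldimethylsilyloxy)ethyl]phenol | C[C@@H](O[Si](C)(C)C(C)(C)C)c1ccc(O)cc1
A4 | alternative 2 | {4-[(1R)-1-(tert-butyldimethylsilyloxy)ethyl]phenoxy}tri(propan-2-yloxy)titanium | CC(C)O[Ti](OC(C)C)(OC(C)C)Oc1ccc([C@@H](C)O[Si](C)(C)C(C)(C)C)cc1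
A5 | alternative 2 | (2S)-3,3-dimethyloxirane-2-carbaldehyde | O=C[C@H]1OC1(C)C
A6 | alternative 2 | (2S,3R)-5-[(1R)-1-(tert-butyldimethylsilyloxy)ethyl]-2-(2-hydroxypropan-2-yl)-2,3-dihydro-1-benzofuran-3-ol | CC(C)(O)[C@H]1Oc2ccc([C@@H](C)O[Si](C)(C)C(C)(C)C)cc2[C@H]1O
A7 | alternative 3 | 1-{4-fluoro-3-[(1E)-3-methylbuta-1,3-dien-1-yl]phenyl}ethanone | C=C(C)/C=C/c1cc(C(C)=O)ccc1F
A8 | alternative 3 | 1-{3-[(1R,2R)-1,2-dihydroxy-3-methylbut-3-en-1-yl]-4-fluorophenyl}ethanone | C=C(C)[C@@H](O)[C@H](O)c1cc(C(C)=O)ccc1F
A9 | alternative 3 | 1-[(2R,3R)-3-hydroxy-2-(prop-1-en-2-yl)-2,3-dihydro-1-benzofuran-5-yl]ethanone (identical with 15) | C=C(C)[C@H]1Oc2ccc(C(C)=O)cc2[C@H]1O
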